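Rings: A = para-phenylene; B = the ring with the free OH; D = meta-phenylene; C = the quinone, numbered C1 (C=O beside the alkylated carbon), C2 (bears CH2CH2–ring A), C3 (bears O–ring D), C4 (second C=O), C5 and C6 (CH=CH).
Retrosynthesis, in order: (a) the benzyl ether on ring B and the C4 oxygen, back to a C1 phenol with a free para carbon C4; (b) the macrocyclic ether bond C3–O–ring D; (c) ring C itself at C2–C3 and C1–C6, giving a siloxyalkyne (C1, C2 and the whole A–B–D chain) and cyclobutenone (C3 to C6); (d) ring B–CH=CH–ring D and ring A–O–ring B.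
Enabling feature: below the quinone oxidation level ring C is a 2-alkylresorcinol monoether, with the chain carbon C2 flanked by the oxygenated carbons C1 and C3 and with only H on C4 to C6. A vinylketene (C3 to C6) and an O-silyl ynol ether (C1, C2) assemble exactly this array regiospecifically, with C3–OH free and C1–O silylated.
Forward: ether A–O–B, then the B–CH2CH2–D bridge, then ester to alkyne to siloxyalkyne. Ring C is built last of the four rings by benzannulation, its new C3–OH closes the 18-membered ring onto the bromide of ring D, and desilylation, oxidation at C4 and debenzylation finish the route.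
Stereochemistry: the target has no stereocentre; the E-alkene of the olefination product is saturated and the one sp3 carbon of the transient vinylcyclobutenone becomes an arene CH.

Key step: step 7

Remark: the 18-membered ring is treated as conformationally mobile (no stable atropisomers), and 1, 2, 4 and 12 are taken as catalogue compounds.

Step 1
Reactants: 1 4-(benzyloxy)-3-hydroxybenzaldehyde; 2 methyl 3-(4-bromophenyl)propanoate
Product: 3 methyl 3-{4-[2-(benzyloxy)-5-formylphenoxy]phenyl}propanoate
Conditions: CuI (10 mol %), N,N-dimethylglycine·HCl (30 mol %), Cs2CO3, dioxane, 90 °C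
Reagents that add atoms: none
Why: Ligand-accelerated Ullmann diaryl ether coupling of an ortho-alkoxyphenol with an unactivated aryl bromide should proceed cleanly, since aldehyde and ester are inert to anhydrous Cs2CO3.

Step 2
Reactants: 3 methyl 3-{4-[2-(benzyloxy)-5-formylphenoxy]phenyl}propanoate; 4 diethyl (3-bromobenzyl)phosphonate
Product: 5 methyl 3-[4-(2-(benzyloxy)-5-[(E)-2-(3-bromophenyl)ethenyl]phenoxy)phenyl]propanoate
Conditions: NaH, THF, 0 °C to rt (anion of 4 formed first, then 3 added)
Reagents that add atoms: none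
Why: Horner–Wadsworth–Emmons olefination of the non-enolisable aldehyde by the benzylic phosphonate anion should give the E-stilbene (geometry irrelevant, as step 3 saturates it), the methyl ester being far less electrophilic than the aldehyde.

Step 3
Reactants: 5 methyl 3-[4-(2-(benzyloxy)-5-[(E)-2-(3-bromophenyl)ethenyl]phenoxy)phenyl]propanoate
Product: 6 methyl 3-[4-(2-(benzyloxy)-5-[2-(3-bromophenyl)ethyl]phenoxy)phenyl]propanoate
Conditions: TsNHNH2, NaOAc, THF/H2O, reflux
Reagents that add atoms: none
Why: Diimide reduction transfers two hydrogens to the C=C bond in a concerted syn fashion and should leave the aryl bromide, benzyl ether and ester untouched, which catalytic hydrogenation would not guarantee.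

Step 4
Reactants: 6 methyl 3-[4-(2-(benzyloxy)-5-[2-(3-bromophenyl)ethyl]phenoxy)phenyl]propanoate
Product: 8 1-(benzyloxy)-4-[2-(3-bromophenyl)ethyl]-2-[4-(but-3-yn-1-yl)phenoxy]benzene, via aldehyde 7 (not isolated)
Conditions: i-Bu2AlH, CH2Cl2, −78 °C; then MeOH, K2CO3, dimethyl (1-diazo-2-oxopropyl)phosphonate, −78 °C to rt
Reagents that add atoms: dimethyl (1-diazo-2-oxopropyl)phosphonate (Ohira–Bestmann reagent), CC(=O)C(=[N+]=[N-])P(=O)(OC)OC
Why: The hydride reduction should stop at the aluminium hemiacetal at −78 °C, which releases aldehyde 7 on adding methanol for Seyferth–Gilbert homologation with the Ohira–Bestmann reagent (one-pot ester-to-alkyne conversion), conditions that tolerate aryl bromide and ethers.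

Step 5
Reactants: 8 1-(benzyloxy)-4-[2-(3-bromophenyl)ethyl]-2-[4-(but-3-yn-1-yl)phenoxy]benzene
Product: 11 {[4-(4-{2-(benzyloxy)-5-[2-(3-bromophenyl)ethyl]phenoxy}phenyl)but-1-yn-1-yl]oxy}tri(propan-2-yl)silane, via lithium acetylide 9 (not isolated), via lithium ynolate 10 (not isolated)
Conditions: LiN(SiMe3)2, THF, −78 °C; t-BuOOLi (from t-BuOOH and LiN(SiMe3)2), −78 to 0 °C; then i-Pr3SiOTf, −78 °C
Reagents that add atoms: tert-butyl hydroperoxide, CC(C)(C)OO; triisopropylsilyl trifluoromethanesulfonate, CC(C)[Si](C(C)C)(C(C)C)OS(=O)(=O)C(F)(F)F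
Why: The amide base deprotonates the alkyne without halogen–lithium exchange at the aryl bromide, lithium tert-butyl peroxide transfers electrophilic oxygen to the acetylide to give the ynolate, and the bulky silyl triflate traps it on oxygen as an isolable silyl ynol ether (acetylide oxidation and O-silylation).

Step 6
Reactants: 12 3-bromocyclobutan-1-one
Product: 13 cyclobut-2-en-1-one
Conditions: n-Bu3N, rt; vacuum transfer into a −78 °C trap; kept as a cold PhMe solution
Reagents that add atoms: none
Why: Amine-mediated E1cB dehydrobromination of the β-bromoketone should give the strained enone, which is separated from the ammonium salt by vacuum transfer and kept cold and dilute to suppress polymerisation.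

Step 7
Reactants: 11 {[4-(4-{2-(benzyloxy)-5-[2-(3-bromophenyl)ethyl]phenoxy}phenyl)but-1-yn-1-yl]oxy}tri(propan-2-yl)silane; 13 cyclobut-2-en-1-one
Product: 18 2-[2-(4-{2-(benzyloxy)-5-[2-(3-bromophenyl)ethyl]phenoxy}phenyl)ethyl]-3-[(triisopropylsilyl)oxy]phenol, via vinylketene 14 (not isolated), via 4-vinylcyclobutenone 15 (not isolated), via dienylketene 16 (not isolated), via cyclohexadienone 17 (not isolated)
Conditions: PhMe, 100 to 110 °C, sealed tube, 13 (1.5 equiv) added slowly
Reagents that add atoms: none
Why: Heating opens 13 by 4π electrocyclic ring opening to vinylketene 14, whose carbonyl carbon (future C3) is attacked by the nucleophilic chain-bearing alkyne carbon C2 of 11 in a regiospecific ketene [2+2] cycloaddition that forms C2–C3 and C1–C6 and gives 15; 15 opens again (4π) to dienylketene 16, which closes (6π) to dienone 17 and tautomerises to phenol 18. The closest known reaction type is the Danheiser benzannulation of cyclobutenones with siloxyalkynes, which gives 2-substituted resorcinol monosilyl ethers. Ring C is closed by the thermal disrotatory 6π electrocyclisation of 16 (ketene carbon C3 onto the vinyl terminus C4), the four-membered ring of 15 being only a transient helper ring from the [2+2] step. No stereocentre survives, because the sp3 carbon C6 of racemic 15 becomes an arene CH. The step needs regioselectivity (OH on C3, silyloxy on C1, chain on C2 between them), which the polarisation of the ynol ether secures, since the oxygen lone pair makes C2 the nucleophile and the ketene carbonyl carbon is the electrophile. It also needs chemoselectivity over ketene dimerisation and cyclobutenone polymerisation, which rests on the high ketenophilicity of the siloxyalkyne, the slow addition of 13 and the absence of any OH or NH group in 11.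

Step 8
Reactants: 18 2-[2-(4-{2-(benzyloxy)-5-[2-(3-bromophenyl)ethyl]phenoxy}phenyl)ethyl]-3-[(triisopropylsilyl)oxy]phenol
Product: 19 macrocyclic diaryl ether (18-membered ring closed by the C3–O–ring D bond; ring C carries OSi(i-Pr)3 at C1, ring B is O-benzylated)
Conditions: CuI (50 mol %), N,N-dimethylglycine·HCl, Cs2CO3, dioxane, 100 °C, 2 mM, slow addition of 18
Reagents that add atoms: none
Why: Intramolecular Ullmann etherification under high dilution should join the only phenol (C3–OH) to the only aryl halide (ring D) in an unstrained 18-membered closure, and because C1–O and C3–O are equivalent positions of a 2-alkylresorcinol, premature silyl loss would lead to the same ring after step 9.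

Step 9
Reactants: 19 macrocyclic diaryl ether with OSi(i-Pr)3 at C1
Product: 20 macrocyclic phenol (free OH at C1 of ring C, ring B O-benzylated)
Conditions: n-Bu4NF, AcOH, THF, 0 °C to rt
Reagents that add atoms: none
Why: Fluoride-mediated desilylation of the aryl silyl ether, buffered with acetic acid so that no free phenoxide sits in basic solution, should release the C1 phenol without touching the ethers.

Step 10
Reactants: 20 macrocyclic phenol
Product: 21 O-benzylmarchantinquinone (the target with the ring B hydroxyl as benzyl ether)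
Conditions: (KO3S)2NO, KH2PO4, acetone/H2O, rt
Reagents that add atoms: Fremy's salt (potassium nitrosodisulfonate), [K+].[K+].[O]N(S(=O)(=O)[O-])S(=O)(=O)[O-]
Why: Teuber oxidation: hydrogen abstraction from the only free phenol and coupling of a second nitroxide radical at the unsubstituted para carbon C4, followed by loss of imidodisulfonate, should give the para-quinone, while the aryl ethers (ring B still benzylated) are inert.

Step 11
Reactants: 21 O-benzylmarchantinquinone
Product: 24 marchantinquinone, via O-benzyl hydroquinone 22 (not isolated), via hydroquinone 23 (not isolated)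
Conditions: H2 (1 atm), Pd/C, EtOAc, rt; filter; then Ag2O (1.1 equiv), EtOAc, rt
Reagents that add atoms: none
Why: Hydrogenolysis of the benzyl ether over Pd/C unavoidably reduces the quinone to the hydroquinone, which Ag2O should re-oxidise at once and selectively, a hydroquinone being far easier to oxidise than the mono-phenol of ring B.

Compound list
1 | 4-(benzyloxy)-3-hydroxybenzaldehyde | O=Cc1ccc(OCc2ccccc2)c(O)c1 | starting material
2 | methyl 3-(4-bromophenyl)propanoate | COC(=O)CCc1ccc(Br)cc1 | starting material
3 | methyl 3-{4-[2-(benzyloxy)-5-formylphenoxy]phenyl}propanoate | COC(=O)CCc1ccc(Oc2cc(C=O)ccc2OCc2ccccc2)cc1 | intermediate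
4 | diethyl (3-bromobenzyl)phosphonate | CCOP(=O)(Cc1cccc(Br)c1)OCC | starting material
5 | methyl 3-[4-(2-(benzyloxy)-5-[(E)-2-(3-bromophenyl)ethenyl]phenoxy)phenyl]propanoate | COC(=O)CCc1ccc(Oc2cc(/C=C/c3cccc(Br)c3)ccc2OCc2ccccc2)cc1 | intermediate
6 | methyl 3-[4-(2-(benzyloxy)-5-[2-(3-bromophenyl)ethyl]phenoxy)phenyl]propanoate | COC(=O)CCc1ccc(Oc2cc(CCc3cccc(Br)c3)ccc2OCc2ccccc2)cc1 | intermediate
7 | 3-[4-(2-(benzyloxy)-5-[2-(3-bromophenyl)ethyl]phenoxy)phenyl]propanal (formed in the flask) | O=CCCc1ccc(Oc2cc(CCc3cccc(Br)c3)ccc2OCc2ccccc2)cc1 | intermediate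
8 | 1-(benzyloxy)-4-[2-(3-bromophenyl)ethyl]-2-[4-(but-3-yn-1-yl)phenoxy]benzene | C#CCCc1ccc(Oc2cc(CCc3cccc(Br)c3)ccc2OCc2ccccc2)cc1 | intermediate
9 | lithium acetylide of 8 (formed in the flask) | [Li]C#CCCc1ccc(Oc2cc(CCc3cccc(Br)c3)ccc2OCc2ccccc2)cc1 | intermediate
10 | lithium 4-(4-{2-(benzyloxy)-5-[2-(3-bromophenyl)ethyl]phenoxy}phenyl)but-1-yn-1-olate (ynolate, formed in the flask) | [Li]OC#CCCc1ccc(Oc2cc(CCc3cccc(Br)c3)ccc2OCc2ccccc2)cc1 | intermediate
11 | {[4-(4-{2-(benzyloxy)-5-[2-(3-bromophenyl)ethyl]phenoxy}phenyl)but-1-yn-1-yl]oxy}tri(propan-2-yl)silane | CC(C)[Si](OC#CCCc1ccc(Oc2cc(CCc3cccc(Br)c3)ccc2OCc2ccccc2)cc1)(C(C)C)C(C)C | intermediate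
12 | 3-bromocyclobutan-1-one | O=C1CC(Br)C1 | starting material
13 | cyclobut-2-en-1-one | O=C1C=CC1 | intermediate
14 | buta-1,3-dien-1-one (vinylketene, formed in the flask) | C=CC=C=O | intermediate
15 | racemic 4-ethenyl-2-[2-(4-{2-(benzyloxy)-5-[2-(3-bromophenyl)ethyl]phenoxy}phenyl)ethyl]-3-[(triisopropylsilyl)oxy]cyclobut-2-en-1-one (formed in the flask) | O=C1C(CCc2ccc(Oc3cc(CCc4cccc(Br)c4)ccc3OCc3ccccc3)cc2)=C(O[Si](C(C)C)(C(C)C)C(C)C)C1C=C | intermediate
16 | dienylketene: 2-[2-(aryl)ethyl]-3-[(triisopropylsilyl)oxy]hexa-1,3,5-trien-1-one, chain carbon and vinyl group cis across the 3,4-double bond (formed in the flask) | O=C=C(CCc1ccc(Oc2cc(CCc3cccc(Br)c3)ccc2OCc2ccccc2)cc1)/C(O[Si](C(C)C)(C(C)C)C(C)C)=C\C=C | intermediate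
17 | 2-[2-(4-{2-(benzyloxy)-5-[2-(3-bromophenyl)ethyl]phenoxy}phenyl)ethyl]-3-[(triisopropylsilyl)oxy]cyclohexa-2,4-dien-1-one (formed in the flask) | O=C1CC=CC(O[Si](C(C)C)(C(C)C)C(C)C)=C1CCc1ccc(Oc2cc(CCc3cccc(Br)c3)ccc2OCc2ccccc2)cc1 | intermediate
18 | 2-[2-(4-{2-(benzyloxy)-5-[2-(3-bromophenyl)ethyl]phenoxy}phenyl)ethyl]-3-[(triisopropylsilyl)oxy]phenol | Oc1cccc(O[Si](C(C)C)(C(C)C)C(C)C)c1CCc1ccc(Oc2cc(CCc3cccc(Br)c3)ccc2OCc2ccccc2)cc1 | intermediate
19 | macrocyclic diaryl ether: 18-membered ring, ring C as 1-(triisopropylsilyloxy)-2-alkyl-3-aryloxybenzene, ring B O-benzylated | CC(C)[Si](Oc1cccc2c1CCc1ccc(cc1)Oc1cc(ccc1OCc1ccccc1)CCc1cccc(c1)O2)(C(C)C)C(C)C | intermediate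
20 | macrocyclic phenol: 19 without the silyl group (free OH at C1 of ring C) | Oc1cccc2c1CCc1ccc(cc1)Oc1cc(ccc1OCc1ccccc1)CCc1cccc(c1)O2 | intermediate
21 | O-benzylmarchantinquinone | O=C1C=CC(=O)C2=C1CCc1ccc(cc1)Oc1cc(ccc1OCc1ccccc1)CCc1cccc(c1)O2 | intermediate
22 | O-benzyl hydroquinone: ring C of 21 reduced to the 1,4-diol (formed in the flask) | Oc1ccc(O)c2c1CCc1ccc(cc1)Oc1cc(ccc1OCc1ccccc1)CCc1cccc(c1)O2 | intermediate
23 | marchantinquinone hydroquinone: ring C 1,4-diol, ring B OH free (formed in the flask) | Oc1ccc(O)c2c1CCc1ccc(cc1)Oc1cc(ccc1O)CCc1cccc(c1)O2 | intermediate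
24 | marchantinquinone | O=C1C=CC(=O)C2=C1CCc1ccc(cc1)Oc1cc(ccc1O)CCc1cccc(c1)O2 | target

Total step count: 11. Longest linear sequence: 10 steps (steps 1 to 5 and 7 to 11); step 6 is a one-step side branch.

Steps most likely to fail

Step 7. Polymerisation of 13 and dimerisation of 14 may outrun the [2+2] capture, and adventitious acid may protonate the ynol ether. The fallback sets out from 11 and returns at 18. Vinylketene 14 is generated at room temperature by 1,4-dehydrochlorination of (E)-but-2-enoyl chloride with Et3N in the presence of 11, so no cyclobutenone is handled. The 3-siloxy-4-vinylcyclobutenone 15 is isolated (F0: no compound outside the list) and then heated alone in PhMe at 110 °C, so that ring opening and 6π closure to 18 occur without free ketene in solution.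

Step 8. Intermolecular etherification to oligomers, reductive loss of bromine and slow catalyst turnover at high dilution may prevail. The fallback sets out from 18 and returns at 19, and reverses the polarity of ring D. Miyaura borylation (B2pin2, Pd(dppf)Cl2, KOAc, dioxane, 80 °C) should give the aryl pinacol boronate F1. An oxidative Chan–Lam macro-etherification (Cu(OAc)2, pyridine, 4 Å sieves, CH2Cl2, air, rt, high dilution) then closes the ring to 19 without heat or carbonate base.

Step 10. Attack at the ortho carbon C6, over-oxidation, or poor conversion of the water-insoluble phenol in the aqueous medium may occur. The fallback sets out from 20 and returns at 21 by the classical nitrogen route. para-Nitrosation (NaNO2, AcOH/EtOH, 0 °C) should give the 4-nitrosophenol F2, and reduction (Na2S2O4, aqueous EtOH) the 4-aminophenol F3. Oxidation to the quinone imine and hydrolysis (FeCl3, aqueous HCl/EtOAc) then give quinone 21.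

Further compounds
F0 | step 7 | none | none
F1 | step 8 | 2-[2-(4-{2-(benzyloxy)-5-[2-(3-(4,4,5,5-tetramethyl-1,3,2-dioxaborolan-2-yl)phenyl)ethyl]phenoxy}phenyl)ethyl]-3-[(triisopropylsilyl)oxy]phenol | Oc1cccc(O[Si](C(C)C)(C(C)C)C(C)C)c1CCc1ccc(Oc2cc(CCc3cccc(B4OC(C)(C)C(C)(C)O4)c3)ccc2OCc2ccccc2)cc1
F2 | step 10 | macrocyclic 4-nitrosophenol (20 with N=O at C4 of ring C) | Oc1ccc(N=O)c2c1CCc1ccc(cc1)Oc1cc(ccc1OCc1ccccc1)CCc1cccc(c1)O2
F3 | step 10 | macrocyclic 4-aminophenol (20 with NH2 at C4 of ring C) | Oc1ccc(N)c2c1CCc1ccc(cc1)Oc1cc(ccc1OCc1ccccc1)CCc1cccc(c1)O2
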